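**Plan**

- Retrosynthesis: the aryl ether C11–O is cut last, then the ring B alkene C7=C8, the C5–C6 bond and the two C4–CH3 bonds. Ring A is then cut at C2–C3 and C5–C10. This leaves a methyl ketone (C2–C1–C10) whose C11 oxygen carries an acrylate (C5–C4–C3).
- Forward: butenolide → C9 by conjugate addition → lactone methylation (C15) and opening with MeLi (C2) → O-bound acrylate → ring A by Michael–Claisen condensation (step 5) → oxolane ring O–C11–C9–C10–C1 → allyl on C5 and two methyls on C4 → ring B by metathesis → reductive loss of the C1 oxygen → ether with isofraxidin.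
- Enabling feature: the C11 oxygen is 1,3 to C10 (O–C11–C9–C10), so an acrylate hung on it reaches C10 through a five-membered transition state. The C3 carbonyl of ring A lies between C2 and, through C4=C5, C5, which matches the C10/C2 enolates of a C1 ketone. The same oxygen later locks the unwanted C1 oxygen as the enol ether of ring O–C11–C9–C10–C1, from which it is removed.
- Stereochemistry: C9 from the rhodium–BINAP catalyst; C10 from the tether (C5 delivered to the enolate face that carries C11, anti to isopropenyl); C5 from allylation anti to the isopropenyl-bearing face of the bicyclic dienone.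

Key step: step 5

Remark: atom numbers are drimane numbers of the target (ring A C1–C5 and C10, ring B C5–C10, C11 the OCH2 carbon on C9, C15 the methyl on C10). The minor C10 epimer of 4, 5 and 7 is carried along because C10 is enolised in step 5.

Step 1
Reactants: 1 furan-2(5H)-one; 2 4,4,5,5-tetramethyl-2-(prop-1-en-2-yl)-1,3,2-dioxaborolane
Product: 3 (4S)-4-(prop-1-en-2-yl)oxolan-2-one
Conditions: [RhCl(C8H12)]2 (2.5 mol%), (S)-BINAP (5.5 mol%), KOH (0.2 equiv), 1,4-dioxane/H2O 10:1, 50 °C
Reagents that add atoms: none
Why: Hayashi–Miyaura conjugate addition of the alkenylboronate to the butenolide, in which the rhodium–BINAP complex selects the face of the C9=C10 double bond and so sets C9 (the ligand antipode is the one expected to give the 4S lactone).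

Step 2
Reactants: 3
Product: 4 (3R,4S)-3-methyl-4-(prop-1-en-2-yl)oxolan-2-one
Conditions: LiN(i-Pr)2 (1.1 equiv), THF, −78 °C; MeI, −78 → −40 °C
Reagents that add atoms: iodomethane, CI
Why: Alkylation of the lactone lithium enolate, which should enter trans to the isopropenyl group on C9 and brings in C15; the configuration at C10 is without consequence because this centre is enolised in step 5.

Step 3
Reactants: 4
Product: 5 (3R,4S)-4-(hydroxymethyl)-3,5-dimethylhex-5-en-2-one
Conditions: MeLi (1.05 equiv), Et2O, −78 °C; then H2O, −78 → 0 °C
Reagents that add atoms: methyllithium, [Li]C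
Why: Single addition of MeLi to the lactone carbonyl (C1), whose lithium hemiketal is stable at −78 °C and opens to the methyl ketone only on work-up, brings in C2 and frees the C11 hydroxyl; no stereocentre is formed.

Step 4
Reactants: 5; 6 ethyl prop-2-ynoate
Product: 7 ethyl (2E)-3-{[(2S,3R)-3-methyl-4-oxo-2-(prop-1-en-2-yl)pentyl]oxy}prop-2-enoate
Conditions: N-methylmorpholine (0.3 equiv), CH2Cl2, 23 °C
Reagents that add atoms: none
Why: Amine-catalysed oxa-Michael addition of the primary alcohol to the propiolate, which should give the (E)-β-alkoxyacrylate and hangs C5–C4–C3 on the C11 oxygen without touching the ketone.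

Step 5
Reactants: 7
Product: 9 (4S)-4-[(2R)-1-hydroxy-3-methylbut-3-en-2-yl]-4-methylcyclohex-5-ene-1,3-dione, via enoate alkoxide 8 (not isolated)
Conditions: KOt-Bu (2.2 equiv), THF/t-BuOH 10:1, 0 → 23 °C; then 1 M HCl, 0 °C
Reagents that add atoms: none
Why: KOt-Bu equilibrates the ketone enolates of 7, and the fully substituted C10 enolate adds 5-exo-trig to C5 of the acrylate held on the C11 oxygen; the ester enolate formed expels the C11 alkoxide (E1cB, the temporary oxolane opens again) to give enoate 8 with the C5–C10 bond in place, and the C2 enolate of 8 then attacks the C3 ester 6-exo-trig (Claisen condensation) to close ring A and form C2–C3. The closest known reaction type is the Michael–Claisen condensation of a methyl ketone with an α,β-unsaturated ester to a cyclohexane-1,3-dione, run here with a β-alkoxy leaving group so that the C4=C5 double bond survives. Ring A is the only ring that remains closed. C10 is the only new stereocentre: the tether can deliver C5 only to the enolate face on which C11 lies, and allylic 1,3-strain keeps H9 in the enolate plane, so the isopropenyl group sits on the opposite face and C10 should come out S relative to the fixed C9. The step needs C10 and not the more accessible C2 enolate as the Michael donor, which ring size secures (five- against seven-membered transition state), and it needs the (Z)-enoate for the Claisen closure, which is secured because the alkoxide re-adds to C5 reversibly, so that E and Z forms of 8 interconvert and everything drains into the deprotonated 1,3-dione.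

Step 6
Reactants: 9
Product: 10 (3R,3aS)-3a-methyl-3-(prop-1-en-2-yl)-2,3-dihydro-1-benzofuran-6(3aH)-one
Conditions: pyridinium p-toluenesulfonate (10 mol%), benzene, reflux, Dean–Stark trap
Reagents that add atoms: none
Why: Acid-catalysed enol etherification of the cyclic 1,3-dione with the tethered primary alcohol under removal of water, in which only the C1 oxygen can close a five-membered ring (O–C11–C9–C10–C1), so that the vinylogous ester should form with C3 as the carbonyl while reversible oxa-Michael addition to C5 is drained.

Step 7
Reactants: 10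
Product: 11 (3R,3aS,4S)-3a-methyl-3-(prop-1-en-2-yl)-4-(prop-2-en-1-yl)-3,3a,4,5-tetrahydro-1-benzofuran-6(2H)-one
Conditions: TiCl4 (1.1 equiv), allyltrimethylsilane (2 equiv), CH2Cl2, −78 °C; then H2O
Reagents that add atoms: allyltrimethylsilane, C=CC[Si](C)(C)C
Why: Sakurai conjugate allylation, in which the allylsilane should add to C5, the unsubstituted β-carbon of the enone arm (C1 carries the donor oxygen and is fully substituted), from the face opposite to C9 and its isopropenyl group that lies under ring A, which places C6 cis to the C10 methyl group as the trans ring fusion requires.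

Step 8
Reactants: 11
Product: 12 (3R,3aS,4R)-3a,5,5-trimethyl-3-(prop-1-en-2-yl)-4-(prop-2-en-1-yl)-3,3a,4,5-tetrahydro-1-benzofuran-6(2H)-one
Conditions: LiN(i-Pr)2 (1.2 equiv), THF, −78 °C, then MeI; repeated in the same flask with LiN(i-Pr)2 (1.5 equiv), MeI, DMPU, −78 → 0 °C
Reagents that add atoms: iodomethane, CI
Why: Stork–Danheiser alkylation of the vinylogous ester, which can be deprotonated only at C4 (C2 is vinylic and C10 quaternary), so that two cycles of base and MeI should give the gem-dimethyl group regiospecifically; no stereocentre is formed.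

Step 9
Reactants: 12
Product: 13 (5R,9R,10S)-1,11-epoxydrima-1,7-dien-3-one (tricyclic enol ether in which the oxygen links C11 and C1)
Conditions: second-generation Grubbs catalyst (5 mol%), toluene, 80 °C
Reagents that add atoms: none
Why: Ring-closing metathesis of the allyl group on C5 with the isopropenyl group on C9, which should close ring B as the trisubstituted C7=C8 cyclohexene with loss of ethene and leaves the stereocentres untouched.

Step 10
Reactants: 13
Product: 14 (4aS,5R,8aR)-5-(hydroxymethyl)-1,1,4a,6-tetramethyl-3,4,4a,5,8,8a-hexahydronaphthalen-2(1H)-one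
Conditions: Li (6 equiv), NH3(l)/THF, −78 → −33 °C; then solid NH4Cl
Reagents that add atoms: none
Why: Dissolving-metal reduction of the β-alkoxy enone, in which two-electron reduction with protonation at C1 gives an enolate that expels the C11 alkoxide and the enone so formed is reduced again to the C2=C3 lithium enolate, so that the quench should give the C3 ketone with C1 and C2 as CH2 and the C11 hydroxyl free, the isolated C7=C8 bond being inert.

Step 11
Reactants: 14; 15 7-hydroxy-6,8-dimethoxy-2H-chromen-2-one (isofraxidin)
Product: 16 7-{[(1R,4aR,8aS)-2,5,5,8a-tetramethyl-6-oxo-1,4,4a,5,6,7,8,8a-octahydronaphthalen-1-yl]methoxy}-6,8-dimethoxy-2H-chromen-2-one (CNP0127079.1)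
Conditions: PPh3 (1.5 equiv), diisopropyl azodicarboxylate (1.5 equiv), THF, 0 → 50 °C
Reagents that add atoms: none
Why: Mitsunobu etherification, in which the C11 hydroxyl is activated as its oxyphosphonium salt and displaced at the CH2 carbon by the acidic phenol, a process that touches neither the stereocentres nor the ketone or the lactone of the coumarin.

**Compound list**

1 | furan-2(5H)-one | O=C1OCC=C1 | starting material
2 | 4,4,5,5-tetramethyl-2-(prop-1-en-2-yl)-1,3,2-dioxaborolane | CC(=C)B1OC(C)(C)C(C)(C)O1 | starting material
3 | (4S)-4-(prop-1-en-2-yl)oxolan-2-one | C=C(C)[C@H]1COC(=O)C1 | intermediate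
4 | (3R,4S)-3-methyl-4-(prop-1-en-2-yl)oxolan-2-one | C=C(C)[C@H]1COC(=O)[C@@H]1C | intermediate
5 | (3R,4S)-4-(hydroxymethyl)-3,5-dimethylhex-5-en-2-one | CC(=C)[C@@H](CO)[C@@H](C)C(C)=O | intermediate
6 | ethyl prop-2-ynoate | C#CC(=O)OCC | starting material
7 | ethyl (2E)-3-{[(2S,3R)-3-methyl-4-oxo-2-(prop-1-en-2-yl)pentyl]oxy}prop-2-enoate | CC(=C)[C@@H](CO/C=C/C(=O)OCC)[C@@H](C)C(C)=O | intermediate
8 | ethyl (4S,5R)-4-acetyl-5-(hydroxymethyl)-4,6-dimethylhepta-2,6-dienoate (E/Z, present as its potassium alkoxide) | CCOC(=O)C=C[C@](C)(C(C)=O)[C@H](CO)C(C)=C | intermediate (not isolated)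
9 | (4S)-4-[(2R)-1-hydroxy-3-methylbut-3-en-2-yl]-4-methylcyclohex-5-ene-1,3-dione (drawn as the diketone, enolised in solution) | CC(=C)[C@@H](CO)[C@]1(C)C=CC(=O)CC1=O | intermediate
10 | (3R,3aS)-3a-methyl-3-(prop-1-en-2-yl)-2,3-dihydro-1-benzofuran-6(3aH)-one | CC(=C)[C@H]1COC2=CC(=O)C=C[C@@]12C | intermediate
11 | (3R,3aS,4S)-3a-methyl-3-(prop-1-en-2-yl)-4-(prop-2-en-1-yl)-3,3a,4,5-tetrahydro-1-benzofuran-6(2H)-one | C=CC[C@H]1CC(=O)C=C2OC[C@H](C(C)=C)[C@]12C | intermediate
12 | (3R,3aS,4R)-3a,5,5-trimethyl-3-(prop-1-en-2-yl)-4-(prop-2-en-1-yl)-3,3a,4,5-tetrahydro-1-benzofuran-6(2H)-one | C=CC[C@H]1C(C)(C)C(=O)C=C2OC[C@H](C(C)=C)[C@]12C | intermediate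
13 | (5R,9R,10S)-1,11-epoxydrima-1,7-dien-3-one | O3C[C@@H]1C(C)=CC[C@H]2C(C)(C)C(=O)C=C3[C@]12C | intermediate
14 | (4aS,5R,8aR)-5-(hydroxymethyl)-1,1,4a,6-tetramethyl-3,4,4a,5,8,8a-hexahydronaphthalen-2(1H)-one | OC[C@@H]1C(C)=CC[C@H]2C(C)(C)C(=O)CC[C@]12C | intermediate
15 | 7-hydroxy-6,8-dimethoxy-2H-chromen-2-one (isofraxidin) | COc1cc2ccc(=O)oc2c(OC)c1O | starting material
16 | 7-{[(1R,4aR,8aS)-2,5,5,8a-tetramethyl-6-oxo-1,4,4a,5,6,7,8,8a-octahydronaphthalen-1-yl]methoxy}-6,8-dimethoxy-2H-chromen-2-one | COc1cc2ccc(=O)oc2c(OC)c1OC[C@@H]1C(C)=CC[C@H]2C(C)(C)C(=O)CC[C@]12C | target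

**Count and risks**

Total step count: 11. Longest linear sequence: 11 steps (1 → 16; 2, 6 and 15 are bought).

Step 5. The 5-exo conjugate addition of the fully substituted C10 enolate to the electron-rich β-alkoxyacrylate may be slower than intermolecular aldol condensation of the methyl ketone, and control of the enolate face by allylic strain may be incomplete. The fallback sets out from 7 and comes back at 9, making the C5–C10 bond under Lewis-acid instead of base activation. Compound 7 is converted (Me3SiCl, NaI, Et3N, MeCN, thermodynamic conditions) into the tetrasubstituted silyl enol ether ethyl (2E)-3-{[(2R)-3-methyl-2-(prop-1-en-2-yl)-4-(trimethylsilyloxy)pent-3-en-1-yl]oxy}prop-2-enoate F1. With TiCl4 in CH2Cl2 at −78 °C this should close by intramolecular Mukaiyama–Michael addition to the oxolane keto ester ethyl 2-[(3R,4R)-3-acetyl-3-methyl-4-(prop-1-en-2-yl)oxolan-2-yl]acetate F2. Treatment of this ester with KOt-Bu in THF then brings about retro-oxa-Michael opening and Claisen closure to 9.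

Step 7. Chemoselectivity may fail: under TiCl4 the isopropenyl double bond can attack the activated dienone intramolecularly, the allylsilane may attack C1 instead of C5, or the facial preference may be weak. The fallback sets out from 10 and comes back at 11 with a nucleophilic allylcopper reagent in place of the Lewis acid and allylsilane: CH2=CHCH2MgBr, CuBr·SMe2 and Me3SiCl in THF at −78 °C, then dilute HCl to cleave the silyl enol ether. Organocopper reagents do not readily substitute β-alkoxy enones, so C5 should remain the site of attack, and no carbocation is formed; nothing is isolated on the way.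

Step 11. Displacement at the neopentyl-type C11 by a phenol flanked by two methoxy groups may be too slow, so that the oxyphosphonium salt decomposes or the alcohol is recovered. The fallback sets out from 14 and comes back at 16 by alkylation of the phenoxide. Compound 14 with (CF3SO2)2O and 2,6-lutidine in CH2Cl2 at −78 °C gives the primary triflate [(1R,4aR,8aS)-2,5,5,8a-tetramethyl-6-oxo-1,4,4a,5,6,7,8,8a-octahydronaphthalen-1-yl]methyl trifluoromethanesulfonate F3. The caesium phenoxide of 15 (Cs2CO3, MeCN, 23 → 50 °C) then displaces the triflate to give 16.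

**Further compounds**

F1 | step 5 | ethyl (2E)-3-{[(2R)-3-methyl-2-(prop-1-en-2-yl)-4-(trimethylsilyloxy)pent-3-en-1-yl]oxy}prop-2-enoate | CCOC(=O)/C=C/OC[C@H](C(C)=C)C(C)=C(C)O[Si](C)(C)C
F2 | step 5 | ethyl 2-[(3R,4R)-3-acetyl-3-methyl-4-(prop-1-en-2-yl)oxolan-2-yl]acetate | CCOC(=O)CC1OC[C@H](C(C)=C)[C@@]1(C)C(C)=O
F0 | step 7 | none | none
F3 | step 11 | [(1R,4aR,8aS)-2,5,5,8a-tetramethyl-6-oxo-1,4,4a,5,6,7,8,8a-octahydronaphthalen-1-yl]methyl trifluoromethanesulfonate | FC(F)(F)S(=O)(=O)OC[C@@H]1C(C)=CC[C@H]2C(C)(C)C(=O)CC[C@]12C
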